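**Retrosynthetic overview**
1. Target ⇒ (2R,3R)-3-aryl-2,3-dimethylcyclopentanone by E-selective bromomethylenation (Wittig, last C–C bond).
2. Ketone ⇒ 2-(1,2-dimethylcyclopent-2-enyl)phenol by hydroboration anti to the aryl group (sets the secondary methyl centre) and one-pot oxidation.
3. Cyclopentenyl phenol ⇒ (S)-aryl 2,3-dimethylcyclopent-2-enyl ether by aromatic Claisen rearrangement (O→C chirality relay that builds the quaternary centre).
4. Ether ⇒ 4-bromo-3-methylphenol + 1-methyl-5-methylidenecyclopentene by enantioselective Pd–H hydro-aryloxylation (the C–O bond that fixes the absolute configuration); diene ⇒ 2-methylcyclopent-2-enone (Wittig).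
5. Rings: none is formed; the arene and the cyclopentane are both bought intact.

The ligand antipode that gives the (S)-ether in step 2 is assigned from the first run.

**Step 1**
Reactants: 1 2-methylcyclopent-2-en-1-one
Product: 2 1-methyl-5-methylidenecyclopent-1-ene
Conditions: Ph3PCH3Br (1.2 equiv), KOtBu (1.15 equiv), Et2O, 0 °C → rt; fractional distillation, used as a solution
Reagents that add atoms: methyltriphenylphosphonium bromide, C[P+](c1ccccc1)(c1ccccc1)c1ccccc1.[Br-]
Why: Wittig methylenation, the non-stabilised ylide adds 1,2 to the enone carbonyl and gives the semicyclic diene; no stereocentre is formed.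

**Step 2**
Reactants: 2 1-methyl-5-methylidenecyclopent-1-ene (1.5 equiv); 3 4-bromo-3-methylphenol
Product: 4 1-bromo-4-{[(1S)-2,3-dimethylcyclopent-2-en-1-yl]oxy}-2-methylbenzene
Conditions: Pd2(dba)3 (2.5 mol %), DTBM-SEGPHOS (6 mol %) in the antipode that leads to the (S)-ether, PhMe, 0 °C → rt
Reagents that add atoms: none
Why: Proposed new method: enantioselective Pd–H 1,4-hydro-aryloxylation of a semicyclic diene, in which the phenol protonates L*Pd(0) to a cationic Pd–H/phenoxide pair, H is delivered to the exocyclic CH2 so that Pd sits as a π-allyl on one ligand-selected face of the 1,2-dimethylcyclopentenyl unit, and phenoxide attacks the less hindered secondary allyl terminus anti to Pd, which forms the C–O bond and sets C1 as S; the closest known reaction types are the racemic Pd-catalysed addition of phenols to 1,3-dienes, enantioselective Pd- and Ni-hydride hydroamination and hydroalkoxylation of acyclic dienes, and Pd-catalysed asymmetric allylic etherification of phenols with cyclic allyl carbonates (which tolerates aryl bromides at room temperature), and it has not been shown for a semicyclic diene giving a cyclic secondary allyl aryl ether.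

**Step 3**
Reactants: 4 1-bromo-4-{[(1S)-2,3-dimethylcyclopent-2-en-1-yl]oxy}-2-methylbenzene
Product: 6 4-bromo-2-[(1R)-1,2-dimethylcyclopent-2-en-1-yl]-5-methylphenol, via ortho-dienone 5 (not isolated)
Conditions: Eu(fod)3 (10 mol %), PhMe, 80 °C
Reagents that add atoms: none
Why: Aromatic Claisen rearrangement ([3,3]), where the ring enforces a suprafacial transition state so that the unhindered ortho carbon (para to the aryl methyl) bonds to C3 of the cyclopentenyl ether on the face the oxygen leaves, transferring the C–O stereocentre of 4 into the quaternary benzylic centre (R) of 6 before dienone 5 enolises; the mild Eu(III) catalyst avoids ionising the allylic ether.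

**Step 4**
Reactants: 6 4-bromo-2-[(1R)-1,2-dimethylcyclopent-2-en-1-yl]-5-methylphenol
Product: 9 (2R,3R)-3-(5-bromo-2-hydroxy-4-methylphenyl)-2,3-dimethylcyclopentan-1-one, via bis-borane 7 (not isolated), via borate-bound alcohol 8 (not isolated)
Conditions: BH3·THF (3 equiv), THF, 0 °C → rt; then NMO (10 equiv), TPAP (5 mol %), 4 Å MS, CH2Cl2, rt; aqueous work-up
Reagents that add atoms: 4-methylmorpholine N-oxide, C[N+]1([O-])CCOCC1
Why: One-pot hydroboration/TPAP–NMO ketonisation, in which BH3 adds syn with boron at the less substituted alkene carbon from the face anti to the aryl group (bound as a bulky ArO–B borate that is a poor internal hydride donor), so the new H at C2 is cis to the quaternary methyl and the C2 methyl is cis to the aryl (2R), and NMO then TPAP/NMO turn C–B into C=O under neutral anhydrous conditions that keep the phenol masked as borate and do not epimerise C2.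

**Step 5**
Reactants: 9 (2R,3R)-3-(5-bromo-2-hydroxy-4-methylphenyl)-2,3-dimethylcyclopentan-1-one
Product: 10 4-bromo-2-[(1R,2R,3E)-3-(bromomethylidene)-1,2-dimethylcyclopentyl]-5-methylphenol
Conditions: Ph3P(CH2Br)Br (4 equiv), NaHMDS (4.9 equiv), THF, −78 °C → rt; aq. NH4Cl
Reagents that add atoms: (bromomethyl)triphenylphosphonium bromide, BrC[P+](c1ccccc1)(c1ccccc1)c1ccccc1.[Br-]
Why: Wittig reaction with the weakly basic bromo-ylide (one equivalent of base is taken by the phenol), which olefinates the ketone without enolising C2 and places bromine on the side of the unbranched α-CH2, away from the methyl-bearing α-carbon, i.e. the E isomer, as in the known bromomethylenation of α-branched hydrindanones.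

**Compound list**
1 | 2-methylcyclopent-2-en-1-one | CC1=CCCC1=O | starting material
2 | 1-methyl-5-methylidenecyclopent-1-ene | C=C1CCC=C1C | intermediate
3 | 4-bromo-3-methylphenol | Cc1cc(O)ccc1Br | starting material
4 | 1-bromo-4-{[(1S)-2,3-dimethylcyclopent-2-en-1-yl]oxy}-2-methylbenzene | CC1=C(C)[C@@H](Oc2ccc(Br)c(C)c2)CC1 | intermediate
5 | 4-bromo-6-[(1S)-1,2-dimethylcyclopent-2-en-1-yl]-3-methylcyclohexa-2,4-dien-1-one (C6 not assigned, lost on enolisation; same spatial arrangement at the quaternary carbon as in 6, the label changes only through CIP priorities) | O=C1C=C(C)C(Br)=CC1[C@]2(C)CCC=C2C | intermediate (not isolated)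
6 | 4-bromo-2-[(1R)-1,2-dimethylcyclopent-2-en-1-yl]-5-methylphenol | Cc1cc(O)c([C@]2(C)CCC=C2C)cc1Br | intermediate
7 | {(1R,2S,3R)-3-[5-bromo-2-(boranyloxy)-4-methylphenyl]-2,3-dimethylcyclopentyl}borane (B on the ring cis to H-2 and to the quaternary methyl, trans to the aryl) | Cc1cc(OB)c([C@]2(C)CC[C@@H](B)[C@@H]2C)cc1Br | intermediate (not isolated)
8 | (1R,2R,3R)-3-(5-bromo-2-hydroxy-4-methylphenyl)-2,3-dimethylcyclopentan-1-ol, held as its borate esters | Cc1cc(O)c([C@]2(C)CC[C@@H](O)[C@@H]2C)cc1Br | intermediate (not isolated)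
9 | (2R,3R)-3-(5-bromo-2-hydroxy-4-methylphenyl)-2,3-dimethylcyclopentan-1-one | Cc1cc(O)c([C@]2(C)CCC(=O)[C@@H]2C)cc1Br | intermediate
10 | 4-bromo-2-[(1R,2R,3E)-3-(bromomethylidene)-1,2-dimethylcyclopentyl]-5-methylphenol | Cc1cc(O)c([C@]2(C)CC/C(=C\Br)[C@@H]2C)cc1Br | target

**Totals**
Total steps: 5. Longest linear sequence: 5 steps (1 → 2 → 4 → 6 → 9 → 10).

**Three steps most likely to fail**

Step 2 (the proposed new step). It may give low ee, the regioisomeric primary ether from hydropalladation at the ring terminus, or lose ee through reversal and C-allylation. The fallback uses known chemistry, sets out from phenol 3 and comes back at ether 4. Commercial 2,3-dimethylcyclopent-2-en-1-one F1 is reduced with (S)-Me-CBS/BH3·SMe2 (alkenyl branch as the large group) to (1R)-2,3-dimethylcyclopent-2-en-1-ol F2. Mitsunobu coupling of F2 with 3 (PPh3, DIAD, THF, 0 °C) proceeds with inversion to give 4; step 1 then falls away.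

Step 3. The secondary allylic ether with a tetrasubstituted alkene may ionise (racemisation, elimination to diene and phenol) before it rearranges to the crowded quaternary centre, and 6 can cyclise onto its alkene under acid. The fallback replaces the sigmatropic shift by a copper-mediated anti-SN2′ arylation; it sets out from phenol 3 and comes back at 6. Phenol 3 is iodinated ortho to OH (NIS, cat. TsOH, MeCN) to 4-bromo-2-iodo-5-methylphenol F3 and silylated (TBSCl, imidazole) to (4-bromo-2-iodo-5-methylphenoxy)(tert-butyl)dimethylsilane F4. Alcohol F2 (made as in the fallback for step 2) is acylated with picolinoyl chloride/Et3N to (1R)-2,3-dimethylcyclopent-2-en-1-yl pyridine-2-carboxylate F5. Iodine–magnesium exchange on F4 (iPrMgCl·LiCl, THF, −40 °C, aryl bromide untouched) gives [4-bromo-2-(tert-butyldimethylsilyloxy)-5-methylphenyl]magnesium chloride F6. With CuBr·SMe2, F6 attacks F5 at the methyl-bearing γ-carbon anti to the picolinate, giving {4-bromo-2-[(1R)-1,2-dimethylcyclopent-2-en-1-yl]-5-methylphenoxy}(tert-butyl)dimethylsilane F7. TBAF then frees 6.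

Step 5. The unstable ylide may convert the hindered ketone poorly, give E/Z mixtures, or epimerise C2 on long reaction times. The fallback builds the alkene and the C–Br bond separately; it sets out from ketone 9 and comes back at 10. Boron-Wittig olefination of 9 with lithiated bis(pinacolato)borylmethane (CH2(Bpin)2, LiTMP, THF, 0 °C; boryl group ends away from the branched α-carbon) gives 4-bromo-2-{(1R,2S,3E)-1,2-dimethyl-3-[(4,4,5,5-tetramethyl-1,3,2-dioxaborolan-2-yl)methylidene]cyclopentyl}-5-methylphenol F8. Stereoretentive bromodeboronation (CuBr2, MeOH/H2O, 50 °C) gives 10.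

**Further compounds**
F1 | step 2 | 2,3-dimethylcyclopent-2-en-1-one (purchased) | CC1=C(C)C(=O)CC1
F2 | step 2 | (1R)-2,3-dimethylcyclopent-2-en-1-ol | CC1=C(C)[C@H](O)CC1
F3 | step 3 | 4-bromo-2-iodo-5-methylphenol | Cc1cc(O)c(I)cc1Br
F4 | step 3 | (4-bromo-2-iodo-5-methylphenoxy)(tert-butyl)dimethylsilane | Cc1cc(O[Si](C)(C)C(C)(C)C)c(I)cc1Br
F5 | step 3 | (1R)-2,3-dimethylcyclopent-2-en-1-yl pyridine-2-carboxylate | CC1=C(C)[C@H](OC(=O)c2ccccn2)CC1
F6 | step 3 | [4-bromo-2-(tert-butyldimethylsilyloxy)-5-methylphenyl]magnesium chloride | Cc1cc(O[Si](C)(C)C(C)(C)C)c([Mg]Cl)cc1Br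
F7 | step 3 | {4-bromo-2-[(1R)-1,2-dimethylcyclopent-2-en-1-yl]-5-methylphenoxy}(tert-butyl)dimethylsilane | Cc1cc(O[Si](C)(C)C(C)(C)C)c([C@]2(C)CCC=C2C)cc1Br
F8 | step 5 | 4-bromo-2-{(1R,2S,3E)-1,2-dimethyl-3-[(4,4,5,5-tetramethyl-1,3,2-dioxaborolan-2-yl)methylidene]cyclopentyl}-5-methylphenol | Cc1cc(O)c([C@]2(C)CC/C(=C\B3OC(C)(C)C(C)(C)O3)[C@@H]2C)cc1Br
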